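**Plan**

- Carotenoid numbering is used: ring C2–C6, isopropenyl C1(C16,C17) on C2, methyl C18 and OH on C5, chain C7–C15 and C15'–C1'.
- The retrosynthesis cuts C7=C8 (Wittig) into a C10 ring aldehyde and a C30 polyenyl phosphonium salt; the salt is cut at C11=C12 and C11'=C12' into a C5 phosphonate ester, the C10 dialdehyde and a C15 salt from pseudoionone.
- The ring aldehyde goes back to a cis-fused β-lactone, in which C5–C6 and O–C7 are cut together to (3S)-6-oxo-3-(prop-1-en-2-yl)heptanoic acid, the ring-opened form of (S)-limonene.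
- Enabling feature: the cyclopentane C2–C6 carries the C5 carbinol β to C7 and cis to it, so C1–C7 with C16–C18 are the ten carbons of limonene with the ring bond moved from C5–C7 to C5–C6.
- Forward: the cyclohexene is opened, the cyclopentane and the oxetanone close together in one step (the only rings made), the lactone is opened to the aldehyde, and the chain is built C15 + C10 + C5 and joined last at C7=C8.
- Stereochemistry: C2 comes from (S)-limonene, C6 from 1,2-induction by C2 and C5 from the cis ring fusion in the key step; the E double bonds come from Wittig and Horner–Wadsworth–Emmons steps with a final iodine-catalysed equilibration.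

Key step: step 3

Remark: pseudoionone is used as its (3E,5E) isomer, the main component of the commercial mixture; residual 5Z material would be removed when the C15 salt and the C25 aldehyde are crystallised.
Remark: the C5 phosphonate ester of step 10 is taken as a purchased building block; it is otherwise one Arbuzov step from ethyl (2E)-4-bromo-2-methylbut-2-enoate and P(OEt)3.
Remark: metal alkoxides that the aqueous work-up only protonates are not counted as separate compounds.

**Route**

Step 1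
Reactants: 1 (S)-(−)-limonene
Product: 3 (3S)-6-oxo-3-(prop-1-en-2-yl)heptanal, via ring ozonide 2 (not isolated)
Conditions: O3 (1.0 equiv, Sudan Red 7B as end-point indicator), CH2Cl2, −78 °C; then PPh3, −78 °C → rt
Reagents that add atoms: ozone, [O-][O+]=O
Why: Criegee ozonolysis is fastest at the electron-rich trisubstituted ring alkene, so one equivalent of ozone, metered by a dye that bleaches once this alkene is consumed, should leave the 1,1-disubstituted isopropenyl group and the C2 stereocentre untouched, and PPh3 reduces ozonide 2 to the two carbonyl groups.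

Step 2
Reactants: 3 (3S)-6-oxo-3-(prop-1-en-2-yl)heptanal
Product: 4 (3S)-6-oxo-3-(prop-1-en-2-yl)heptanoic acid
Conditions: NaClO2, NaH2PO4, 2-methylbut-2-ene, t-BuOH/H2O, 0 °C → rt
Reagents that add atoms: sodium chlorite, [Na+].[O-]Cl=O
Why: In this Pinnick oxidation chlorous acid converts only the aldehyde into the acid, the ketone is inert, and 2-methylbut-2-ene takes up the HOCl that would otherwise add to the isopropenyl group.

Step 3
Reactants: 4 (3S)-6-oxo-3-(prop-1-en-2-yl)heptanoic acid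
Product: 7 (1R,2S,5S)-5-methyl-2-(prop-1-en-2-yl)-6-oxabicyclo[3.2.0]heptan-7-one, via acyloxypyridinium triflate 5 (not isolated), via acylammonium triflate 6 (not isolated)
Conditions: 2-bromo-1-propylpyridinium triflate (1.5 equiv), 4-pyrrolidinopyridine (1.5 equiv), i-Pr2NEt (3 equiv), CH2Cl2, rt, 4 added by syringe pump
Reagents that add atoms: none
Why: The carboxylate displaces bromide from the pyridinium salt, 4-pyrrolidinopyridine takes over the acyl group, and i-Pr2NEt removes the now acidic C6–H of acylammonium ion 6 to give an ammonium enolate that adds through C6 to the C5 ketone, after which the tertiary alkoxide attacks C7 and expels the pyridine. The closest known reaction type is the nucleophile-catalysed aldol-lactonization of keto acids to cis-fused bicyclic β-lactones. The cyclopentane closes by a 5-exo-trig aldol addition with the enolate double bond outside the new ring (enolexo), and the oxetanone closes by a 4-exo-trig acyl substitution. C6 is set by the C2 stereocentre, because allylic 1,3-strain holds the C2–H bond in the plane of the enolate so that the ketone tether reaches C6 from the face opposite to isopropenyl (isopropenyl pseudo-equatorial in the envelope-like transition state) and C7 ends trans to it; C5 is set by the ring fusion, since only the aldolate with oxygen cis to C7 can close the four-membered ring and the other can revert by retro-aldol. The step needs enolisation at C6 in preference to the ketone α-positions, secured by the much higher acidity of the acylammonium α-protons, a single ring size, secured by the four-atom tether, and lactonisation faster than dehydration of the aldolate, secured by the acylammonium acceptor held cis to the alkoxide.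

Step 4
Reactants: 7 (1R,2S,5S)-5-methyl-2-(prop-1-en-2-yl)-6-oxabicyclo[3.2.0]heptan-7-one
Product: 8 (1R,2S,5S)-2-hydroxy-N-methoxy-N,2-dimethyl-5-(prop-1-en-2-yl)cyclopentane-1-carboxamide
Conditions: MeNH(OMe)·HCl, Me2AlCl, CH2Cl2, 0 °C → rt; aq. KNaC4H4O6 (tartrate)
Reagents that add atoms: N,O-dimethylhydroxylamine hydrochloride, CNOC.Cl
Why: The chloroaluminium amide formed from Me2AlCl and the amine salt attacks the strained acyl–oxygen bond of the β-lactone (Weinreb aminolysis), the tertiary C5–O bond cannot be opened by substitution, and no stereocentre is touched.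

Step 5
Reactants: 8 (1R,2S,5S)-2-hydroxy-N-methoxy-N,2-dimethyl-5-(prop-1-en-2-yl)cyclopentane-1-carboxamide
Product: 9 (1R,2S,5S)-N-methoxy-N,2-dimethyl-5-(prop-1-en-2-yl)-2-[(triethylsilyl)oxy]cyclopentane-1-carboxamide
Conditions: Et3SiOTf, 2,6-lutidine, CH2Cl2, −78 → 0 °C
Reagents that add atoms: triethylsilyl trifluoromethanesulfonate, CC[Si](CC)(CC)OS(=O)(=O)C(F)(F)F
Why: The silyl triflate with 2,6-lutidine is reactive enough for a tertiary alcohol, and the silyl ether blocks retro-aldol cleavage and dehydration of the aldol unit in the basic steps that follow.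

Step 6
Reactants: 9 (1R,2S,5S)-N-methoxy-N,2-dimethyl-5-(prop-1-en-2-yl)-2-[(triethylsilyl)oxy]cyclopentane-1-carboxamide
Product: 11 (1R,2S,5S)-2-methyl-5-(prop-1-en-2-yl)-2-[(triethylsilyl)oxy]cyclopentane-1-carbaldehyde, via aluminium hemiaminal 10 (not isolated)
Conditions: i-Bu2AlH, THF, −78 °C; then aq. KNaC4H4O6 (tartrate), 0 °C
Reagents that add atoms: none
Why: Hydride addition to the Weinreb amide stops at the chelated aluminium hemiaminal 10, which releases the aldehyde only on work-up, so there is no over-reduction and the cold, non-basic conditions should leave C6 unchanged.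

Step 7
Reactants: 12 pseudoionone, (3E,5E)-6,10-dimethylundeca-3,5,9-trien-2-one
Product: 13 (4E,6E)-3,7,11-trimethyldodeca-1,4,6,10-tetraen-3-ol (racemic)
Conditions: CH2=CHMgBr, THF, 0 °C; aq. NH4Cl
Reagents that add atoms: vinylmagnesium bromide (CH2=CHMgBr), C=C[Mg]Br
Why: The Grignard reagent adds 1,2 to the carbonyl group of the dienone, and the new carbinol centre, formed as a racemate, is lost in the next step.

Step 8
Reactants: 13 (4E,6E)-3,7,11-trimethyldodeca-1,4,6,10-tetraen-3-ol
Product: 14 [(2E,4E,6E)-3,7,11-trimethyldodeca-2,4,6,10-tetraen-1-yl]triphenylphosphonium bromide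
Conditions: PPh3·HBr, MeOH, rt
Reagents that add atoms: triphenylphosphine hydrobromide, [Br-].c1ccc(cc1)[PH+](c1ccccc1)c1ccccc1
Why: Acid ionises the doubly allylic tertiary alcohol to a delocalised cation that PPh3 captures at the primary terminus (allylic transposition), which gives the conjugated phosphonium salt with the thermodynamically preferred E geometry.

Step 9
Reactants: 14 [(2E,4E,6E)-3,7,11-trimethyldodeca-2,4,6,10-tetraen-1-yl]triphenylphosphonium bromide; 15 (2E,4E,6E)-2,7-dimethylocta-2,4,6-trienedial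
Product: 17 C25 aldehyde 12'-apo-ψ-caroten-12'-al (all-E), via C15 ylide 16 (not isolated)
Conditions: 15 (2.5 equiv), NaOMe (1.05 equiv, slow addition), CH2Cl2/MeOH, 0 °C → rt; crystallisation
Reagents that add atoms: none
Why: Wittig olefination with the conjugated ylide 16 forms C11'=C12' mainly as the E isomer, excess dialdehyde and slow addition of base hold the reaction at mono-olefination because the product aldehyde is the less electrophilic one, and crystallisation should remove the hindered 11'Z isomer.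

Step 10
Reactants: 17 C25 aldehyde 12'-apo-ψ-caroten-12'-al; 18 ethyl (2E)-4-(diethoxyphosphoryl)-2-methylbut-2-enoate
Product: 20 ethyl 8'-apo-ψ-caroten-8'-oate (all-E C30 ester), via sodium phosphonate 19 (not isolated)
Conditions: NaH, THF, 0 °C; then 17, 0 °C → rt
Reagents that add atoms: none
Why: The Horner–Wadsworth–Emmons reaction of the stabilised phosphonate anion 19 with the polyenal forms C11=C12 with the E selectivity usual for such anions and brings in C8–C11 with C19.

Step 11
Reactants: 20 ethyl 8'-apo-ψ-caroten-8'-oate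
Product: 21 8'-apo-ψ-caroten-8'-ol (all-E C30 allylic alcohol)
Conditions: i-Bu2AlH, CH2Cl2, −78 → 0 °C; aq. KNaC4H4O6 (tartrate)
Reagents that add atoms: none
Why: i-Bu2AlH reduces the conjugated ester by 1,2-addition to the allylic alcohol without touching the polyene.

Step 12
Reactants: 21 8'-apo-ψ-caroten-8'-ol
Product: 22 (8'-apo-ψ-caroten-8'-yl)triphenylphosphonium bromide (all-E C30 salt)
Conditions: PPh3·HBr, MeOH/CH2Cl2, rt, dark
Reagents that add atoms: triphenylphosphine hydrobromide, [Br-].c1ccc(cc1)[PH+](c1ccccc1)c1ccccc1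
Why: As in step 8, acid generates a polyenyl cation from the allylic alcohol and PPh3 adds at the terminal carbon C8, the position that keeps the whole polyene conjugated.

Step 13
Reactants: 11 (1R,2S,5S)-2-methyl-5-(prop-1-en-2-yl)-2-[(triethylsilyl)oxy]cyclopentane-1-carbaldehyde; 22 (8'-apo-ψ-caroten-8'-yl)triphenylphosphonium bromide
Product: 25 all-E C40 triethylsilyl ether, via C30 ylide 23 (not isolated), via 7Z isomer 24 (not isolated)
Conditions: NaN(SiMe3)2, THF, −78 → −20 °C; then 11, −78 °C → rt; then I2 (cat.), hexane/CH2Cl2, diffuse daylight, rt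
Reagents that add atoms: none
Why: Wittig olefination of the aldehyde with ylide 23, preformed at low temperature so that no free base can enolise the aldehyde at C6, forms C7=C8 as an E/Z mixture, and iodine atoms add reversibly to the unhindered 7Z bond of 24 and equilibrate it to the all-E polyene.

Step 14
Reactants: 25 all-E C40 triethylsilyl ether
Product: 26 (1S,2R,3S)-1-methyl-2-[(1E,3E,5E,7E,9E,11E,13E,15E,17E,19E)-3,7,12,16,20,24-hexamethylpentacosa-1,3,5,7,9,11,13,15,17,19,23-undecaen-1-yl]-3-(prop-1-en-2-yl)cyclopentan-1-ol (target)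
Conditions: Bu4NF, THF, 0 °C → rt, dark; recrystallisation
Reagents that add atoms: none
Why: Fluoride cleaves the Si–O bond of the tertiary silyl ether, driven by the strong Si–F bond, under conditions that should neither isomerise the polyene nor affect the three stereocentres.

**Compound list**

1 | (S)-(−)-limonene, (4S)-1-methyl-4-(prop-1-en-2-yl)cyclohex-1-ene | CC1=CC[C@H](CC1)C(C)=C | starting material
2 | ring ozonide, (4S)-1-methyl-4-(prop-1-en-2-yl)-7,8,9-trioxabicyclo[4.2.1]nonane (both bridgehead diastereomers) | CC12CC[C@H](C(C)=C)CC(OO1)O2 | intermediate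
3 | (3S)-6-oxo-3-(prop-1-en-2-yl)heptanal | C=C(C)[C@H](CC=O)CCC(C)=O | intermediate
4 | (3S)-6-oxo-3-(prop-1-en-2-yl)heptanoic acid | C=C(C)[C@H](CC(=O)O)CCC(C)=O | intermediate
5 | 2-{[(3S)-6-oxo-3-(prop-1-en-2-yl)heptanoyl]oxy}-1-propylpyridin-1-ium trifluoromethanesulfonate | C=C(C)[C@H](CC(=O)Oc1cccc[n+]1CCC)CCC(C)=O.[O-]S(=O)(=O)C(F)(F)F | intermediate
6 | 1-[(3S)-6-oxo-3-(prop-1-en-2-yl)heptanoyl]-4-(pyrrolidin-1-yl)pyridin-1-ium trifluoromethanesulfonate | C=C(C)[C@H](CC(=O)[n+]1ccc(cc1)N1CCCC1)CCC(C)=O.[O-]S(=O)(=O)C(F)(F)F | intermediate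
7 | (1R,2S,5S)-5-methyl-2-(prop-1-en-2-yl)-6-oxabicyclo[3.2.0]heptan-7-one | C=C(C)[C@H]1CC[C@]2(C)OC(=O)[C@H]12 | intermediate
8 | (1R,2S,5S)-2-hydroxy-N-methoxy-N,2-dimethyl-5-(prop-1-en-2-yl)cyclopentane-1-carboxamide | C=C(C)[C@H]1CC[C@](C)(O)[C@@H]1C(=O)N(C)OC | intermediate
9 | (1R,2S,5S)-N-methoxy-N,2-dimethyl-5-(prop-1-en-2-yl)-2-[(triethylsilyl)oxy]cyclopentane-1-carboxamide | C=C(C)[C@H]1CC[C@](C)(O[Si](CC)(CC)CC)[C@@H]1C(=O)N(C)OC | intermediate
10 | diisobutylaluminium N,O-hemiaminal from 9, {[methoxy(methyl)amino][(1R,2S,5S)-2-methyl-5-(prop-1-en-2-yl)-2-[(triethylsilyl)oxy]cyclopentyl]methoxy}bis(2-methylpropyl)alumane | C=C(C)[C@H]1CC[C@](C)(O[Si](CC)(CC)CC)[C@@H]1C(O[Al](CC(C)C)CC(C)C)N(C)OC | intermediate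
11 | (1R,2S,5S)-2-methyl-5-(prop-1-en-2-yl)-2-[(triethylsilyl)oxy]cyclopentane-1-carbaldehyde | C=C(C)[C@H]1CC[C@](C)(O[Si](CC)(CC)CC)[C@@H]1C=O | intermediate
12 | pseudoionone, (3E,5E)-6,10-dimethylundeca-3,5,9-trien-2-one | CC(=O)/C=C/C=C(\C)CCC=C(C)C | starting material
13 | (4E,6E)-3,7,11-trimethyldodeca-1,4,6,10-tetraen-3-ol (racemic) | C=CC(C)(O)/C=C/C=C(\C)CCC=C(C)C | intermediate
14 | [(2E,4E,6E)-3,7,11-trimethyldodeca-2,4,6,10-tetraen-1-yl]triphenylphosphonium bromide | [Br-].c1ccc(cc1)[P+](c1ccccc1)(c1ccccc1)C/C=C(C)/C=C/C=C(\C)CCC=C(C)C | intermediate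
15 | (2E,4E,6E)-2,7-dimethylocta-2,4,6-trienedial | O=C/C(C)=C/C=C/C=C(C)/C=O | starting material
16 | C15 ylide, (2E,4E,6E)-3,7,11-trimethyl-1-(triphenylphosphonio)dodeca-2,4,6,10-tetraen-1-ide | c1ccc(cc1)[P+](c1ccccc1)(c1ccccc1)[CH-]/C=C(C)/C=C/C=C(\C)CCC=C(C)C | intermediate
17 | 12'-apo-ψ-caroten-12'-al, (2E,4E,6E,8E,10E,12E,14E)-2,7,11,15,19-pentamethylicosa-2,4,6,8,10,12,14,18-octaenal | O=C/C(C)=C/C=C/C=C(C)/C=C/C=C(C)/C=C/C=C(\C)CCC=C(C)C | intermediate
18 | ethyl (2E)-4-(diethoxyphosphoryl)-2-methylbut-2-enoate | CCOC(=O)/C(C)=C/CP(=O)(OCC)OCC | starting material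
19 | sodium salt of the carbanion of 18, sodium (2E)-1-(diethoxyphosphoryl)-4-ethoxy-3-methyl-4-oxobut-2-en-1-ide | CCOC(=O)/C(C)=C/[CH-]P(=O)(OCC)OCC.[Na+] | intermediate
20 | ethyl 8'-apo-ψ-caroten-8'-oate, ethyl (2E,4E,6E,8E,10E,12E,14E,16E,18E)-2,6,11,15,19,23-hexamethyltetracosa-2,4,6,8,10,12,14,16,18,22-decaenoate | CCOC(=O)/C(C)=C/C=C/C(C)=C/C=C/C=C(C)/C=C/C=C(C)/C=C/C=C(\C)CCC=C(C)C | intermediate
21 | 8'-apo-ψ-caroten-8'-ol, (2E,4E,6E,8E,10E,12E,14E,16E,18E)-2,6,11,15,19,23-hexamethyltetracosa-2,4,6,8,10,12,14,16,18,22-decaen-1-ol | OC/C(C)=C/C=C/C(C)=C/C=C/C=C(C)/C=C/C=C(C)/C=C/C=C(\C)CCC=C(C)C | intermediate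
22 | [(2E,4E,6E,8E,10E,12E,14E,16E,18E)-2,6,11,15,19,23-hexamethyltetracosa-2,4,6,8,10,12,14,16,18,22-decaen-1-yl]triphenylphosphonium bromide | [Br-].c1ccc(cc1)[P+](c1ccccc1)(c1ccccc1)C/C(C)=C/C=C/C(C)=C/C=C/C=C(C)/C=C/C=C(C)/C=C/C=C(\C)CCC=C(C)C | intermediate
23 | C30 ylide, the 1-ide of 22 after loss of HBr | c1ccc(cc1)[P+](c1ccccc1)(c1ccccc1)[CH-]/C(C)=C/C=C/C(C)=C/C=C/C=C(C)/C=C/C=C(C)/C=C/C=C(\C)CCC=C(C)C | intermediate
24 | 7Z isomer of 25, the (1Z,3E,5E,7E,9E,11E,13E,15E,17E,19E)-undecaenyl compound | C=C(C)[C@H]1CC[C@](C)(O[Si](CC)(CC)CC)[C@@H]1\C=C/C(C)=C/C=C/C(C)=C/C=C/C=C(C)/C=C/C=C(C)/C=C/C=C(\C)CCC=C(C)C | intermediate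
25 | triethyl({(1S,2R,3S)-1-methyl-2-[(1E,3E,5E,7E,9E,11E,13E,15E,17E,19E)-3,7,12,16,20,24-hexamethylpentacosa-1,3,5,7,9,11,13,15,17,19,23-undecaen-1-yl]-3-(prop-1-en-2-yl)cyclopentyl}oxy)silane | C=C(C)[C@H]1CC[C@](C)(O[Si](CC)(CC)CC)[C@@H]1/C=C/C(C)=C/C=C/C(C)=C/C=C/C=C(C)/C=C/C=C(C)/C=C/C=C(\C)CCC=C(C)C | intermediate
26 | CNP0222499.1, (1S,2R,3S)-1-methyl-2-[(1E,3E,5E,7E,9E,11E,13E,15E,17E,19E)-3,7,12,16,20,24-hexamethylpentacosa-1,3,5,7,9,11,13,15,17,19,23-undecaen-1-yl]-3-(prop-1-en-2-yl)cyclopentan-1-ol | C=C(C)[C@H]1CC[C@](C)(O)[C@@H]1/C=C/C(C)=C/C=C/C(C)=C/C=C/C=C(C)/C=C/C=C(C)/C=C/C=C(\C)CCC=C(C)C | target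

**Count and risks**

Total step count: 14. Longest linear sequence: 8 steps (steps 1–6, 13 and 14 from 1; equally steps 7–14 from 12).

Steps most likely to fail:

Step 3. The facial bias exerted by C2 may be eroded, or the acylammonium ion may be consumed by intermolecular acylation before it adds to the ketone. The fallback sets out from keto aldehyde 3 and comes back at Weinreb amide 8, forming C5–C6 through a chelated metal enolate instead.
- Amine-catalysed α-bromination of the aldehyde (NBS, cat. secondary amine, CH2Cl2, 0 °C) should give (3R)-2-bromo-6-oxo-3-(prop-1-en-2-yl)heptanal F1.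
- NaClO2 oxidation would give (3R)-2-bromo-6-oxo-3-(prop-1-en-2-yl)heptanoic acid F2, and Me3SiCHN2 in MeOH/toluene methyl (3R)-2-bromo-6-oxo-3-(prop-1-en-2-yl)heptanoate F3.
- An intramolecular Reformatsky reaction with SmI2 (THF, −78 °C) should close the ring; the samarium enolate chelated to the ketone places the ester cis to the new hydroxyl and trans to isopropenyl, giving methyl (1R,2S,5S)-2-hydroxy-2-methyl-5-(prop-1-en-2-yl)cyclopentane-1-carboxylate F4.
- Aminolysis with MeNH(OMe)·HCl and i-PrMgCl (THF, −20 °C) then gives 8.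

Step 13. The basic ylide may enolise the hindered β-silyloxy aldehyde, with loss of triethylsilanolate or epimerisation at C6, and the 7Z/7E equilibration may stay incomplete. The fallback sets out from aldehyde 11 and comes back at silyl ether 25, moving the final union to C11=C12.
- Horner–Wadsworth–Emmons reaction with ethyl (2E)-4-(diethoxyphosphoryl)-3-methylbut-2-enoate (LiN(SiMe3)2, THF, −78 → 0 °C), whose small and weakly basic anion should set C7=C8 as E, would give ethyl (2E,4E)-3-methyl-5-[(1R,2S,5S)-2-methyl-5-(prop-1-en-2-yl)-2-[(triethylsilyl)oxy]cyclopentyl]penta-2,4-dienoate F5.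
- Reduction with i-Bu2AlH would give (2E,4E)-3-methyl-5-[(1R,2S,5S)-2-methyl-5-(prop-1-en-2-yl)-2-[(triethylsilyl)oxy]cyclopentyl]penta-2,4-dien-1-ol F6.
- Bromination under neutral conditions (CBr4, PPh3, CH2Cl2, 0 °C) would give {[(1S,2R,3S)-2-[(1E,3E)-5-bromo-3-methylpenta-1,3-dien-1-yl]-1-methyl-3-(prop-1-en-2-yl)cyclopentyl]oxy}triethylsilane F7, and PPh3 would convert it into [(2E,4E)-3-methyl-5-[(1R,2S,5S)-2-methyl-5-(prop-1-en-2-yl)-2-[(triethylsilyl)oxy]cyclopentyl]penta-2,4-dien-1-yl]triphenylphosphonium bromide F8.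
- Wittig reaction of F8 with the C25 aldehyde 17 (NaOMe, CH2Cl2/MeOH; then heptane, 80 °C) forms C11=C12, where a Z isomer is hindered and reverts on heating, and gives 25.

Step 1. Ozone may not discriminate cleanly between the two alkenes, so that the isopropenyl group is cleaved as well. The fallback sets out from 1 and comes back at 3.
- Epoxidation with m-CPBA (CH2Cl2, 0 °C), which is selective for the trisubstituted ring alkene, would give (4S)-1-methyl-4-(prop-1-en-2-yl)-7-oxabicyclo[4.1.0]heptane F9 as a cis/trans mixture, both of which converge.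
- H5IO6 (THF/H2O, rt) hydrolyses the epoxide and cleaves the diol to keto aldehyde 3.

**Further compounds**

F1 | step 3 | (3R)-2-bromo-6-oxo-3-(prop-1-en-2-yl)heptanal (both C2 epimers) | C=C(C)[C@H](C(Br)C=O)CCC(C)=O
F2 | step 3 | (3R)-2-bromo-6-oxo-3-(prop-1-en-2-yl)heptanoic acid (both C2 epimers) | C=C(C)[C@H](C(Br)C(=O)O)CCC(C)=O
F3 | step 3 | methyl (3R)-2-bromo-6-oxo-3-(prop-1-en-2-yl)heptanoate (both C2 epimers) | C=C(C)[C@H](C(Br)C(=O)OC)CCC(C)=O
F4 | step 3 | methyl (1R,2S,5S)-2-hydroxy-2-methyl-5-(prop-1-en-2-yl)cyclopentane-1-carboxylate | C=C(C)[C@H]1CC[C@](C)(O)[C@@H]1C(=O)OC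
F5 | step 13 | ethyl (2E,4E)-3-methyl-5-[(1R,2S,5S)-2-methyl-5-(prop-1-en-2-yl)-2-[(triethylsilyl)oxy]cyclopentyl]penta-2,4-dienoate | C=C(C)[C@H]1CC[C@](C)(O[Si](CC)(CC)CC)[C@@H]1/C=C/C(C)=C/C(=O)OCC
F6 | step 13 | (2E,4E)-3-methyl-5-[(1R,2S,5S)-2-methyl-5-(prop-1-en-2-yl)-2-[(triethylsilyl)oxy]cyclopentyl]penta-2,4-dien-1-ol | C=C(C)[C@H]1CC[C@](C)(O[Si](CC)(CC)CC)[C@@H]1/C=C/C(C)=C/CO
F7 | step 13 | {[(1S,2R,3S)-2-[(1E,3E)-5-bromo-3-methylpenta-1,3-dien-1-yl]-1-methyl-3-(prop-1-en-2-yl)cyclopentyl]oxy}triethylsilane | C=C(C)[C@H]1CC[C@](C)(O[Si](CC)(CC)CC)[C@@H]1/C=C/C(C)=C/CBr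
F8 | step 13 | [(2E,4E)-3-methyl-5-[(1R,2S,5S)-2-methyl-5-(prop-1-en-2-yl)-2-[(triethylsilyl)oxy]cyclopentyl]penta-2,4-dien-1-yl]triphenylphosphonium bromide | C=C(C)[C@H]1CC[C@](C)(O[Si](CC)(CC)CC)[C@@H]1/C=C/C(C)=C/C[P+](c1ccccc1)(c1ccccc1)c1ccccc1.[Br-]
F9 | step 1 | (4S)-1-methyl-4-(prop-1-en-2-yl)-7-oxabicyclo[4.1.0]heptane (cis/trans mixture) | CC12CC[C@H](C(C)=C)CC1O2
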